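**Retrosynthetic overview**
1. Target ⇒ (MOM removal, C5=O → C5=CH2) α‑chloro keto‑γ‑lactone ⇒ one‑pot carboxylate conjugate addition and enolate chlorination on the C5–C7 enone. The lactone ring is formed last and this sets C6 and C7.
2. ⇒ C8–C17 bond by replacing the bridgehead hemiketal OH of an 11‑oxabicyclo[5.3.1]undecenone with a propionate bis‑silyl ketene acetal.
3. ⇒ Key step: oxidative furan → pyranone ring expansion (Achmatowicz) of a [6](2,5)furanophane carbinol. It turns the 5,8‑oxygen bridge into the 4,8‑ether bridge.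
4. ⇒ Ten‑membered carbocycle by Ni/Cr closure of C4–C5, C9–C10 by a titanium syn‑aldol with 5‑bromofurfural, and C2–C3 by (Z)‑γ‑alkoxyallylboration.
5. ⇒ Cyclohexane ring first, by asymmetric Diels–Alder reaction. Ring order: cyclohexane → furanophane (C10 ring) → pyranone → γ‑lactone.

Assumption: 3‑(methoxymethoxy)prop‑1‑ene is taken as a catalogue compound (otherwise allyl alcohol + MOMCl adds one step off the main line).
Locants: briarane numbering is used throughout. C1 is the quaternary carbon bearing CH3‑15. C1–C10 form the ten‑membered ring. C1 and C10–C14 form the six‑membered ring. C16 sits on C5, C17–C19 belong to the lactone, and C20 sits on C11.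

Step 1
Reactants: 1 (E)-buta-1,3-dien-1-yl acetate; 2 methacrolein
Product: 3 (1S,6R)-6-formyl-6-methylcyclohex-2-en-1-yl acetate
Conditions: o‑tolyl‑oxazaborolidinium triflimide from diphenylprolinol (10 mol %, the antipode that leaves the Cα‑Si face of 2 open), CH2Cl2, −78 → −40 °C
Reagents that add atoms: none
Why: Catalytic asymmetric Diels–Alder reaction in which the 1‑acetoxy group directs "ortho" bond formation, the formyl‑endo transition state puts CHO (C2) cis to OAc (C14), and the chiral Lewis acid exposes only one face of 2, so C1 and C14 are set together.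

Step 2
Reactants: 3 (1S,6R)-6-formyl-6-methylcyclohex-2-en-1-yl acetate
Product: 4 (1S,6R)-6-formyl-6-methyl-4-oxocyclohex-2-en-1-yl acetate
Conditions: CrO3, 3,5‑dimethylpyrazole, CH2Cl2, −20 °C
Reagents that add atoms: chromium trioxide O=[Cr](=O)=O
Why: Allylic C–H oxidation with the CrO3–dimethylpyrazole complex takes the only free allylic CH2 (C11) to the enone, the anhydrous medium spares the neopentyl aldehyde, and no stereocentre is touched.

Step 3
Reactants: 4 (1S,6R)-6-formyl-6-methyl-4-oxocyclohex-2-en-1-yl acetate; 5 3-(methoxymethoxy)prop-1-ene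
Product: 8 (1S,6S)-6-[(1R,2R)-1-hydroxy-2-(methoxymethoxy)but-3-en-1-yl]-6-methyl-4-oxocyclohex-2-en-1-yl acetate, via lithiated allyl ether 6 (not isolated), via alkoxyallylborane 7 (not isolated)
Conditions: 5, s‑BuLi, THF, −78 °C; (−)‑Ipc2BOMe; BF3·OEt2; then 4, −78 °C; HOCH2CH2NH2, rt
Reagents that add atoms: none
Why: Brown (Z)‑γ‑alkoxyallylboration, in which the aldehyde reacts far faster than the enone, the chair transition state turns the Z‑borane into the syn (threo) C2‑OH/C3‑OMOM pair, and the Ipc groups derived from (+)‑α‑pinene select the aldehyde face that gives 2R.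

Step 4
Reactants: 8 (1S,6S)-6-[(1R,2R)-1-hydroxy-2-(methoxymethoxy)but-3-en-1-yl]-6-methyl-4-oxocyclohex-2-en-1-yl acetate
Product: 9 (1S,6R)-6-[(1R,2R)-1,2-bis(methoxymethoxy)but-3-en-1-yl]-6-methyl-4-oxocyclohex-2-en-1-yl acetate
Conditions: MOMCl, i‑Pr2NEt, DMAP (cat.), ClCH2CH2Cl, 50 °C
Reagents that add atoms: chloromethyl methyl ether COCCl
Why: O‑alkylation (MOM protection) of the hindered C2‑OH under a mild amine base keeps the C14 acetate and all stereocentres, and leaves both diol oxygens under one group that comes off in a single last step.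

Step 5
Reactants: 9 (1S,6R)-6-[(1R,2R)-1,2-bis(methoxymethoxy)but-3-en-1-yl]-6-methyl-4-oxocyclohex-2-en-1-yl acetate; 10 5-bromofuran-2-carbaldehyde
Product: 12 (9S,10S)-bromofuryl syn-aldol of 9 (new C9–C10 bond on the β face of ring A), via titanium dienolate 11 (not isolated)
Conditions: LiHMDS, THF, −78 °C; ClTi(Oi‑Pr)3, −78 → −40 °C; 10, −78 °C
Reagents that add atoms: none
Why: Directed aldol addition in which kinetic α′‑deprotonation of the enone is possible only at C10, the triisopropoxytitanium enolate of a cyclic (E‑configured) ketone adds to aromatic aldehydes through a boat‑like transition state to give the syn aldol (C9), and the aldehyde approaches anti to the C2 chain and the C14 acetate (C10).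

Step 6
Reactants: 12 (9S,10S)-bromofuryl syn-aldol of 9
Product: 13 9,14-diacetate (C9-OH of 12 acetylated)
Conditions: Ac2O, pyridine, DMAP (cat.), CH2Cl2, 0 °C
Reagents that add atoms: acetic anhydride CC(=O)OC(C)=O
Why: DMAP‑catalysed acylation installs the C9 acetate of the target with retention and removes the C9 carbinol as a competing partner in the later furan oxidation.

Step 7
Reactants: 13 9,14-diacetate
Product: 14 saturated C11 ketone (C12=C13 of 13 reduced)
Conditions: [(Ph3P)CuH]6, H2O (5 equiv), degassed toluene, rt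
Reagents that add atoms: none
Why: Conjugate reduction with Stryker's reagent delivers hydride only to the enone β‑carbon C13 and leaves the vinyl group, bromofuran and esters alone, and the copper enolate (C11=C12) has no β‑leaving group, so both acetates survive and no stereocentre changes.

Step 8
Reactants: 14 saturated C11 ketone
Product: 16 C4 aldehyde (vinyl group of 14 cleaved to CHO), via vicinal diol 15 (not isolated)
Conditions: OsO4 (2 mol %), NaIO4, 2,6‑lutidine, dioxane–H2O, rt
Reagents that add atoms: osmium tetroxide O=[Os](=O)(=O)=O; sodium periodate [Na+].[O-]I(=O)(=O)=O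
Why: Lemieux–Johnson cleavage acts on the only alkene left in the molecule, and the buffered medium keeps the α‑alkoxy aldehyde (C3) from epimerising.

Step 9
Reactants: 16 C4 aldehyde
Product: 17 [6](2,5)furanophane alcohol (C1–C10 carbocycle closed, furan = C5–C8, 4-OH, C11 ketone)
Conditions: CrCl2 (8 equiv), NiCl2 (2 mol %), DMF, 2 mM, rt
Reagents that add atoms: none
Why: Nozaki–Hiyama–Kishi reaction in which the furylchromium(III) species formed from the C5–Br bond adds only to the aldehyde, the trans‑diequatorial C2 and C9 arms on ring A pre‑organise the closure, and Felkin–Anh attack anti to the C3‑OMOM group gives the 3,4‑anti carbinol (C4).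

Step 10
Reactants: 17 [6](2,5)furanophane alcohol
Product: 18 11(20)-methylene furanophane alcohol
Conditions: Tebbe reagent (2.5 equiv), pyridine, THF–toluene, −40 → 0 °C
Reagents that add atoms: Tebbe reagent C[Al-]1(C)C[Ti]([Cl+]1)(C1C=CC=C1)C1C=CC=C1
Why: Tebbe methylenation converts the C11 ketone through an oxatitanacyclobutane faster than it touches esters at low temperature, and being non‑basic it avoids E1cB loss of the β‑acetoxy group at C9 and epimerisation at C10.

Step 11
Reactants: 18 11(20)-methylene furanophane alcohol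
Product: 20 bridged pyranone hemiketal (4,8-epoxy bridge; C5 ketone; C6=C7; 8-OH), via macrocyclic Z-enedione 19 (not isolated)
Conditions: NBS, NaHCO3, THF–H2O (4:1), 0 °C
Reagents that add atoms: water O
Why: Achmatowicz oxidative ring expansion in which bromonium/hydration opens the electron‑rich furan to the Z‑enedione, the free C4‑OH (C9 is blocked as acetate) adds across the ring to the C8 ketone, the five‑membered furan becomes the six‑membered pyranone, the 11‑oxabicyclo[6.2.1] frame becomes the 11‑oxabicyclo[5.3.1] frame of the target, and the bridge forces C3 and C9 cis so that C8 follows from C4.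

Step 12
Reactants: 21 propionic acid
Product: 22 1,1-bis(trimethylsilyloxy)prop-1-ene
Conditions: LDA (2.1 equiv, commercial solution), THF, −78 → 0 °C; TMSCl (2.3 equiv), rt; distil
Reagents that add atoms: chlorotrimethylsilane C[Si](C)(C)Cl
Why: Double deprotonation and double O‑silylation (silyl ketene acetal formation) give a nucleophile without an E/Z issue that releases the free acid on work‑up.

Step 13
Reactants: 20 bridged pyranone hemiketal; 22 1,1-bis(trimethylsilyloxy)prop-1-ene
Product: 24 C19 carboxylic acid (8-[(1R)-1-carboxyethyl] bridged pyranone), via trimethylsilyl ester 23 (not isolated)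
Conditions: 22 (3 equiv), TMSOTf (20 mol %), 2,6‑di‑tert‑butyl‑4‑methylpyridine (30 mol %), CH2Cl2, −78 → −20 °C; then pH 4 citrate buffer–THF
Reagents that add atoms: none
Why: Proposed new method: Mukaiyama‑type C–C substitution at a bridgehead hemiketal, in which TMSOTf silylates and ionises the C8‑OH to a twisted but still oxygen‑stabilised bridgehead oxocarbenium ion (its C=O+ bond is trans only within the flexible eight‑membered ring), the single open exo trajectory enforces retention at C8, and the staggered open transition state places C(OTMS)2 anti to C9 and the methyl group next to the ring oxygen to give 17R; the closest known reactions are Lewis‑acid C‑glycosylation and silane reduction of monocyclic Achmatowicz hemiketals and substitution of bridgehead α‑halo ethers of 9‑oxabicyclo[3.3.1]nonane.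

Step 14
Reactants: 24 C19 carboxylic acid
Product: 25 6-chloro-5-oxo-7,8-γ-lactone (Cl cis to the lactone oxygen)
Conditions: KHMDS (1.0 equiv), 18‑crown‑6, THF, −78 °C; NCS (1.05 equiv), −78 → −20 °C
Reagents that add atoms: N-chlorosuccinimide O=C1CCC(=O)N1Cl
Why: Proposed new method: chlorinative oxa‑Michael lactonisation, in which the crown‑activated carboxylate adds 5‑exo to C7 from the only face it can reach (cis to C17), and under proton‑free conditions the resulting C5 enolate is chlorinated at C6 from the exo face because the endo face is covered by the C9–C10–C1–C2–C3 bridge, so Cl ends cis to the lactone oxygen; the closest known reactions are base‑mediated intramolecular oxa‑Michael lactonisation, Michael‑initiated enolate halogenation and halolactonisation.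

Step 15
Reactants: 25 6-chloro-5-oxo-7,8-γ-lactone
Product: 26 2,3-bis(methoxymethyl) ether of the target
Conditions: Tebbe reagent (1.3 equiv), pyridine, THF–toluene, −78 → −20 °C
Reagents that add atoms: Tebbe reagent C[Al-]1(C)C[Ti]([Cl+]1)(C1C=CC=C1)C1C=CC=C1
Why: Tebbe methylenation is non‑basic, so the activated C5 ketone is converted before the lactone or acetates react and without retro‑Michael opening, HCl loss or epimerisation at C6.

Step 16
Reactants: 26 2,3-bis(methoxymethyl) ether of the target
Product: 27 CNP0176535.1 (target)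
Conditions: Me2BBr (5 equiv), CH2Cl2, −78 °C; then sat. aq NaHCO3–THF
Reagents that add atoms: none
Why: Lewis‑acid acetal cleavage with bromodimethylborane removes both MOM groups at −78 °C without Brønsted acid, so the two exocyclic alkenes, the allylic chloride, the acetates and the lactone are kept and no stereocentre is touched.

**Compound list**
1 | (E)-buta-1,3-dien-1-yl acetate | C=C/C=C/OC(C)=O | starting material
2 | methacrolein | C=C(C)C=O | starting material
3 | (1S,6R)-6-formyl-6-methylcyclohex-2-en-1-yl acetate (CHO cis to OAc) | C1C=C[C@H](OC(C)=O)[C@@](C=O)(C)C1 | intermediate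
4 | (1S,6R)-6-formyl-6-methyl-4-oxocyclohex-2-en-1-yl acetate | O=C1C=C[C@H](OC(C)=O)[C@@](C=O)(C)C1 | intermediate
5 | 3-(methoxymethoxy)prop-1-ene | C=CCOCOC | starting material
6 | (Z)-3-(methoxymethoxy)allyllithium (not isolated) | [Li]C/C=C\OCOC | intermediate
7 | (Z)-γ-(methoxymethoxy)allyldiisopinocampheylborane, Ipc from (+)-α-pinene (not isolated) | COCO/C=C\CB([C@@H]1C[C@@H]2C[C@H]([C@H]1C)C2(C)C)[C@@H]1C[C@@H]2C[C@H]([C@H]1C)C2(C)C | intermediate
8 | (1S,6S)-6-[(1R,2R)-1-hydroxy-2-(methoxymethoxy)but-3-en-1-yl]-6-methyl-4-oxocyclohex-2-en-1-yl acetate | O=C1C=C[C@H](OC(C)=O)[C@@]([C@@H](O)[C@H](OCOC)C=C)(C)C1 | intermediate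
9 | (1S,6R)-6-[(1R,2R)-1,2-bis(methoxymethoxy)but-3-en-1-yl]-6-methyl-4-oxocyclohex-2-en-1-yl acetate | O=C1C=C[C@H](OC(C)=O)[C@@]([C@@H](OCOC)[C@H](OCOC)C=C)(C)C1 | intermediate
10 | 5-bromofuran-2-carbaldehyde | O=Cc1ccc(Br)o1 | starting material
11 | triisopropoxytitanium cross-conjugated dienolate of 9, C10=C11–O–Ti (not isolated) | CC(C)O[Ti](OC(C)C)(OC(C)C)OC1C=C[C@H](OC(C)=O)[C@@]([C@@H](OCOC)[C@H](OCOC)C=C)(C)C=1 | intermediate
12 | (9S,10S)-bromofuryl syn-aldol of 9: C10 carries (S)-(5-bromofuran-2-yl)(hydroxy)methyl, trans to the C2 chain | O=C1C=C[C@H](OC(C)=O)[C@@]([C@@H](OCOC)[C@H](OCOC)C=C)(C)[C@H]1[C@H](O)c1ccc(Br)o1 | intermediate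
13 | 9,14-diacetate of 12 | O=C1C=C[C@H](OC(C)=O)[C@@]([C@@H](OCOC)[C@H](OCOC)C=C)(C)[C@H]1[C@H](OC(C)=O)c1ccc(Br)o1 | intermediate
14 | saturated C11 ketone (12,13-dihydro-13) | O=C1CC[C@H](OC(C)=O)[C@@]([C@@H](OCOC)[C@H](OCOC)C=C)(C)[C@H]1[C@H](OC(C)=O)c1ccc(Br)o1 | intermediate
15 | vicinal diol from the vinyl group of 14, epimers at the new carbinol (not isolated) | O=C1CC[C@H](OC(C)=O)[C@@]([C@@H](OCOC)[C@H](OCOC)C(O)CO)(C)[C@H]1[C@H](OC(C)=O)c1ccc(Br)o1 | intermediate
16 | C4 aldehyde | O=C1CC[C@H](OC(C)=O)[C@@]([C@@H](OCOC)[C@H](OCOC)C=O)(C)[C@H]1[C@H](OC(C)=O)c1ccc(Br)o1 | intermediate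
17 | [6](2,5)furanophane alcohol: C1–C10 carbocycle trans-fused to the cyclohexanone, furan carbons C5–C8, 4-OH anti to 3-OMOM, 2,3-bis-OMOM, 9,14-diacetate | O=C1CC[C@H](OC(C)=O)[C@@]2(C)[C@H]1[C@H](OC(C)=O)c1ccc(o1)[C@@H](O)[C@@H](OCOC)[C@@H]2OCOC | intermediate
18 | 11(20)-methylene furanophane alcohol | C=C1CC[C@H](OC(C)=O)[C@@]2(C)[C@H]1[C@H](OC(C)=O)c1ccc(o1)[C@@H](O)[C@@H](OCOC)[C@@H]2OCOC | intermediate
19 | macrocyclic (6Z)-5,8-dione with free 4-OH (not isolated) | C=C1CC[C@H](OC(C)=O)[C@@]2(C)[C@H]1[C@H](OC(C)=O)C(=O)/C=C\C(=O)[C@@H](O)[C@@H](OCOC)[C@@H]2OCOC | intermediate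
20 | bridged pyranone hemiketal: 4,8-epoxy bridge (11-oxabicyclo[5.3.1]), C5 ketone, C6=C7, exo 8-OH | C=C1CC[C@H](OC(C)=O)[C@@]2(C)[C@H]1[C@H](OC(C)=O)[C@@]1(O)O[C@H](C(=O)C=C1)[C@@H](OCOC)[C@@H]2OCOC | intermediate
21 | propionic acid | CCC(=O)O | starting material
22 | 1,1-bis(trimethylsilyloxy)prop-1-ene | CC=C(O[Si](C)(C)C)O[Si](C)(C)C | intermediate
23 | trimethylsilyl ester of 24 (not isolated) | C=C1CC[C@H](OC(C)=O)[C@@]2(C)[C@H]1[C@H](OC(C)=O)[C@@]1([C@@H](C)C(=O)O[Si](C)(C)C)O[C@H](C(=O)C=C1)[C@@H](OCOC)[C@@H]2OCOC | intermediate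
24 | C19 carboxylic acid: 20 with the 8-OH replaced by (1R)-1-carboxyethyl (C17–C19) | C=C1CC[C@H](OC(C)=O)[C@@]2(C)[C@H]1[C@H](OC(C)=O)[C@@]1([C@@H](C)C(=O)O)O[C@H](C(=O)C=C1)[C@@H](OCOC)[C@@H]2OCOC | intermediate
25 | 6-chloro-5-oxo-7,8-γ-lactone, Cl, O-7 and C17 on the same face of the pyran ring | C=C1CC[C@H](OC(C)=O)[C@@]2(C)[C@H]1[C@H](OC(C)=O)[C@@]13O[C@H](C(=O)[C@H](Cl)[C@@H]1OC(=O)[C@@H]3C)[C@@H](OCOC)[C@@H]2OCOC | intermediate
26 | 2,3-bis(methoxymethyl) ether of the target | C=C1CC[C@H](OC(C)=O)[C@@]2(C)[C@H]1[C@H](OC(C)=O)[C@@]13O[C@H](C(=C)[C@H](Cl)[C@@H]1OC(=O)[C@@H]3C)[C@@H](OCOC)[C@@H]2OCOC | intermediate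
27 | CNP0176535.1, (1S,2R,3S,4R,6S,7R,8R,9S,10S,14S,17R) | C=C1CC[C@H](OC(C)=O)[C@@]2(C)[C@H]1[C@H](OC(C)=O)[C@@]13O[C@H](C(=C)[C@H](Cl)[C@@H]1OC(=O)[C@@H]3C)[C@@H](O)[C@@H]2O | target

**Totals**
- Total step count: 16.
- Longest linear sequence: 15 (steps 1–11 and 13–16).

**The three steps most likely to fail**

**Step 13 (proposed new step).**
- Risk: the bridgehead cation may not form under catalytic TMSOTf, or 22 may add in Mukaiyama–Michael fashion at C7.
- The fallback sets out from 20 and comes back at 24.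
- SOCl2 and pyridine in CH2Cl2 at −20 °C convert the hemiketal into the isolable bridgehead α‑chloro ether F1.
- AgOTf (1.2 equiv) with the hindered pyridine base at −78 °C, in the presence of 22, then abstracts the chloride irreversibly.
- This is Koenigs–Knorr‑type C‑glycosylation of an α‑chloro ether with a silyl ketene acetal, a known reaction class that includes bridgehead α‑halo ethers.
- The silyl ester 23 formed in this way is hydrolysed on work‑up to 24.

**Step 14 (proposed new step).**
- Risk: protonation may outrun chlorination, or the α‑chloro ketone may lose the carboxylate again.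
- The fallback sets out from 24 and comes back at 25, and separates the two events with known chemistry.
- Catalytic DBU in CH2Cl2 closes the ring by ordinary intramolecular oxa‑Michael addition to give the 5‑oxo‑7,8‑γ‑lactone F2.
- TMSOTf and Et3N at 0 °C give the C5 silyl enol ether F3. Enolisation can only go towards C6 because C4 is a bridgehead.
- NCS in CH2Cl2 at −40 °C chlorinates F3 from the exo face to give 25.

**Step 15.**
- Risk: the α‑chloro‑β‑acyloxy ketone may decompose with the Lewis‑acidic Ti/Al reagent, or the lactone may compete.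
- The fallback sets out from 25 and comes back at 26, and replaces the metallacycle olefination by a Peterson sequence.
- Me3SiCH2MgCl with anhydrous CeCl3 in THF at −78 °C adds selectively to the ketone to give the β‑hydroxysilane F4. Either C5 epimer serves.
- Aqueous HF in MeCN at 0 °C then brings about the acid Peterson elimination to 26.

**Further compounds**
F1 | step 13 | bridgehead α-chloro ether (8-Cl analogue of 20) | C=C1CC[C@H](OC(C)=O)[C@@]2(C)[C@H]1[C@H](OC(C)=O)[C@@]1(Cl)O[C@H](C(=O)C=C1)[C@@H](OCOC)[C@@H]2OCOC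
F2 | step 14 | 5-oxo-7,8-γ-lactone (6-deschloro 25) | C=C1CC[C@H](OC(C)=O)[C@@]2(C)[C@H]1[C@H](OC(C)=O)[C@@]13O[C@H](C(=O)C[C@@H]1OC(=O)[C@@H]3C)[C@@H](OCOC)[C@@H]2OCOC
F3 | step 14 | C5 trimethylsilyl enol ether of F2 (C5=C6) | C=C1CC[C@H](OC(C)=O)[C@@]2(C)[C@H]1[C@H](OC(C)=O)[C@@]13O[C@H](C(O[Si](C)(C)C)=C[C@@H]1OC(=O)[C@@H]3C)[C@@H](OCOC)[C@@H]2OCOC
F4 | step 15 | β-hydroxysilane: 5-hydroxy-5-(trimethylsilylmethyl) adduct of 25, C5 configuration not defined | C=C1CC[C@H](OC(C)=O)[C@@]2(C)[C@H]1[C@H](OC(C)=O)[C@@]13O[C@H](C(O)(C[Si](C)(C)C)[C@H](Cl)[C@@H]1OC(=O)[C@@H]3C)[C@@H](OCOC)[C@@H]2OCOC
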